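The route rests on cutting the C8–O–C4' ether on its aromatic side. In ring B, C4' lies between the methoxy-bearing carbons C3' and C5' and para to C1', the carbon that carries the propenyl chain. A formyl group at C1' therefore activates C4' towards fluoride displacement and later becomes that chain. In one operation the C8 potassium alkoxide of an enantiopure erythro diol, whose O7 and ring A phenol are both methoxymethyl (MOM) ethers, displaces fluoride from 4-fluoro-3,5-dimethoxybenzaldehyde and joins the two halves without touching either stereocentre. C8 comes from ethyl (S)-lactate; C7 is set by a chelation-controlled ketone reduction.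

Key step: step 10

Remark: neolignan locants are used (ring A side: C7 carbinol carbon, C8 ether-bearing carbon, C9 methyl; ring B: primed locants); the target is the erythro (7R,8S) isomer, (1R,2S) in the systematic names.

Step 1
Reactants: 1 ethyl (S)-lactate
Product: 2 ethyl (2S)-2-(benzyloxy)propanoate
Conditions: BnOC(=NH)CCl3 (1.3 equiv), TfOH (5 mol%), cyclohexane–CH2Cl2 2:1, rt
Reagents that add atoms: benzyl 2,2,2-trichloroacetimidate, N=C(OCc1ccccc1)C(Cl)(Cl)Cl
Why: Acid-catalysed O-benzylation with a trichloroacetimidate transfers benzyl to the hydroxyl without base, so the lactate α-carbon is not enolised and stays S, and the benzyloxy group is the chelating handle for step 5.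

Step 2
Reactants: 2 ethyl (2S)-2-(benzyloxy)propanoate
Product: 3 (2S)-2-(benzyloxy)-N-methoxy-N-methylpropanamide
Conditions: MeNH(OMe)·HCl (1.5 equiv), i-PrMgCl (3.0 equiv), THF, –20 → 0 °C; aq NH4Cl
Reagents that add atoms: N,O-dimethylhydroxylamine hydrochloride, CNOC.Cl
Why: Weinreb amide formation by ester aminolysis, in which the chloromagnesium amide made in the flask adds to the ester at low temperature faster than it can deprotonate the α-carbon, so C8 should stay S.

Step 3
Reactants: 4 4-bromo-2,6-dimethoxyphenol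
Product: 5 5-bromo-1,3-dimethoxy-2-(methoxymethoxy)benzene
Conditions: NaH (1.2 equiv), MOMCl (1.3 equiv), DMF, 0 °C → rt
Reagents that add atoms: chloromethyl methyl ether, COCCl
Why: Williamson-type O-alkylation of the sodium phenoxide with MOMCl gives an acetal that masks the phenol against n-BuLi and against the alkoxide chemistry of step 10.

Step 4
Reactants: 5 5-bromo-1,3-dimethoxy-2-(methoxymethoxy)benzene; 3 (2S)-2-(benzyloxy)-N-methoxy-N-methylpropanamide
Product: 7 (2S)-2-(benzyloxy)-1-[3,5-dimethoxy-4-(methoxymethoxy)phenyl]propan-1-one, via aryllithium 6 (not isolated)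
Conditions: 5 (1.2 equiv), n-BuLi (1.15 equiv), THF, –78 °C; then 3 (1.0 equiv), –78 → –40 °C; aq NH4Cl
Reagents that add atoms: none
Why: Bromine–lithium exchange followed by Weinreb ketone synthesis, in which the lithium-chelated tetrahedral adduct survives until the quench, so neither over-addition nor base-mediated enolisation of the α-benzyloxy ketone (which would racemise C8) should occur.

Step 5
Reactants: 7 (2S)-2-(benzyloxy)-1-[3,5-dimethoxy-4-(methoxymethoxy)phenyl]propan-1-one
Product: 8 (1R,2S)-2-(benzyloxy)-1-[3,5-dimethoxy-4-(methoxymethoxy)phenyl]propan-1-ol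
Conditions: Zn(BH4)2 (1.5 equiv, freshly made from ZnCl2 and NaBH4 in Et2O), Et2O, –20 → 0 °C; aq NH4Cl
Reagents that add atoms: none
Why: Chelation-controlled hydride reduction, in which zinc bridges the carbonyl and benzyloxy oxygens in a five-membered ring and hydride arrives on the carbonyl face next to H8 and away from the C9 methyl, which should set C7 as R and give the anti (erythro) alcohol.

Step 6
Reactants: 8 (1R,2S)-2-(benzyloxy)-1-[3,5-dimethoxy-4-(methoxymethoxy)phenyl]propan-1-ol
Product: 9 5-[(1R,2S)-2-(benzyloxy)-1-(methoxymethoxy)propyl]-1,3-dimethoxy-2-(methoxymethoxy)benzene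
Conditions: MOMCl (3 equiv), i-Pr2NEt (4 equiv), CH2Cl2, 0 → 40 °C
Reagents that add atoms: chloromethyl methyl ether, COCCl
Why: O-Alkylation of the secondary alcohol with MOMCl under amine base places on O7 an acetal that cannot migrate to a neighbouring alkoxide, as step 10 requires, and no bond to a stereocentre is broken.

Step 7
Reactants: 9 5-[(1R,2S)-2-(benzyloxy)-1-(methoxymethoxy)propyl]-1,3-dimethoxy-2-(methoxymethoxy)benzene
Product: 10 (1R,2S)-1-[3,5-dimethoxy-4-(methoxymethoxy)phenyl]-1-(methoxymethoxy)propan-2-ol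
Conditions: H2 (1 atm), Pd/C (10 wt% Pd), EtOAc, rt
Reagents that add atoms: none
Why: Catalytic hydrogenolysis of the benzyl ether in a neutral, non-alcoholic solvent should free O8 selectively, because the hindered secondary benzylic C7–O acetal bond is cleaved much more slowly than the primary benzyl–O bond.

Step 8
Reactants: 11 syringaldehyde (4-hydroxy-3,5-dimethoxybenzaldehyde)
Product: 12 4-formyl-2,6-dimethoxyphenyl sulfurofluoridate
Conditions: SO2F2 (balloon), Et3N (2 equiv), CH2Cl2, rt
Reagents that add atoms: sulfuryl fluoride, O=S(=O)(F)F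
Why: Sulfur–fluoride exchange, in which the phenoxide of the acidic para-formyl phenol attacks sulfur of SO2F2 and displaces one fluoride while the aldehyde stays inert.

Step 9
Reactants: 12 4-formyl-2,6-dimethoxyphenyl sulfurofluoridate
Product: 13 4-fluoro-3,5-dimethoxybenzaldehyde
Conditions: NMe4F (anhydrous, 2 equiv), DMF, rt → 80 °C
Reagents that add atoms: tetramethylammonium fluoride, C[N+](C)(C)C.[F-]
Why: Nucleophilic deoxyfluorination of an aryl fluorosulfonate, in which fluoride attacks the ipso carbon activated by the para formyl group and fluorosulfate leaves, and the aldehyde, lacking α-hydrogens, tolerates anhydrous fluoride.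

Step 10
Reactants: 10 (1R,2S)-1-[3,5-dimethoxy-4-(methoxymethoxy)phenyl]-1-(methoxymethoxy)propan-2-ol; 13 4-fluoro-3,5-dimethoxybenzaldehyde
Product: 15 4-{[(1R,2S)-1-[3,5-dimethoxy-4-(methoxymethoxy)phenyl]-1-(methoxymethoxy)propan-2-yl]oxy}-3,5-dimethoxybenzaldehyde, via potassium alkoxide 14 (not isolated)
Conditions: KN(SiMe3)2 (1.0 equiv), THF, –20 °C; then 13 (1.3 equiv), DMF, 0 °C → rt
Reagents that add atoms: none
Why: Nucleophilic aromatic substitution by addition–elimination: the alkoxide oxygen adds to C4' of 13 to give a Meisenheimer anion whose charge is delocalised onto the para formyl oxygen, and loss of fluoride restores ring B with the new O8–C4' bond. The closest known reaction type is the etherification of 4-fluorobenzaldehydes by secondary potassium alkoxides in dipolar aprotic solvents. No ring is closed and no stereocentre is created; because the bond forms at the aromatic carbon, the C8–O bond is never broken and the (7R,8S) configuration from steps 1 and 5 should pass through unchanged. Two selectivities are needed: arylation at O8 and not O7, secured by the acetal on O7, which cannot shift to a neighbouring alkoxide as a silyl or acyl group would; and substitution at C4' in preference to consumption of the formyl group, secured by using exactly one equivalent of base, so that only reversible hemiacetal formation competes with irreversible fluoride loss. Fluoride is the leaving group of choice because the rate-limiting addition is fastest at a C–F carbon, which offsets the shielding by the two flanking methoxy groups.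

Step 11
Reactants: 15 4-{[(1R,2S)-1-[3,5-dimethoxy-4-(methoxymethoxy)phenyl]-1-(methoxymethoxy)propan-2-yl]oxy}-3,5-dimethoxybenzaldehyde
Product: 16 2-{[(1R,2S)-1-[3,5-dimethoxy-4-(methoxymethoxy)phenyl]-1-(methoxymethoxy)propan-2-yl]oxy}-1,3-dimethoxy-5-[(1E)-prop-1-en-1-yl]benzene
Conditions: 5-(ethylsulfonyl)-1-phenyl-1H-tetrazole (1.5 equiv), KN(SiMe3)2 (1.4 equiv), DME, –60 °C; then 15, –60 °C → rt
Reagents that add atoms: 5-(ethylsulfonyl)-1-phenyl-1H-tetrazole, CCS(=O)(=O)c1nnnn1-c1ccccc1
Why: Julia–Kocienski olefination, in which the metalated sulfone adds to the aldehyde, the adduct undergoes Smiles transfer of the tetrazolyl group and loses SO2 and tetrazolonate, and the phenyltetrazolyl sulfone with a potassium counter-ion in DME should favour the (E)-propenyl group while acetals and the aryl ether stay inert.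

Step 12
Reactants: 16 2-{[(1R,2S)-1-[3,5-dimethoxy-4-(methoxymethoxy)phenyl]-1-(methoxymethoxy)propan-2-yl]oxy}-1,3-dimethoxy-5-[(1E)-prop-1-en-1-yl]benzene
Product: 18 (1R,2S)-2-{2,6-dimethoxy-4-[(1E)-prop-1-en-1-yl]phenoxy}-1-(4-hydroxy-3,5-dimethoxyphenyl)propan-1-ol, via bis(bromomethyl) ether 17 (not isolated)
Conditions: Me2BBr (5 equiv), CH2Cl2, –78 °C; then THF–sat. aq NaHCO3, 0 °C
Reagents that add atoms: none
Why: Lewis-acid acetal cleavage with Me2BBr, in which boron binds the terminal methoxy oxygen of each MOM group and bromide captures the O–CH2 carbon to give bromomethyl ethers that the bicarbonate quench hydrolyses to the phenol and the C7 alcohol; no bond to C7 or C8 is broken, so the configuration should be kept, and at –78 °C the propenyl group should be spared.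

Compound list
1 | ethyl (S)-lactate | C[C@H](O)C(=O)OCC | starting material
2 | ethyl (2S)-2-(benzyloxy)propanoate | CCOC(=O)[C@H](C)OCc1ccccc1 | intermediate
3 | (2S)-2-(benzyloxy)-N-methoxy-N-methylpropanamide | CON(C)C(=O)[C@H](C)OCc1ccccc1 | intermediate
4 | 4-bromo-2,6-dimethoxyphenol | Oc1c(OC)cc(Br)cc1OC | starting material
5 | 5-bromo-1,3-dimethoxy-2-(methoxymethoxy)benzene | COCOc1c(OC)cc(Br)cc1OC | intermediate
6 | [3,5-dimethoxy-4-(methoxymethoxy)phenyl]lithium (not isolated) | [Li]c1cc(OC)c(OCOC)c(OC)c1 | intermediate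
7 | (2S)-2-(benzyloxy)-1-[3,5-dimethoxy-4-(methoxymethoxy)phenyl]propan-1-one | C[C@H](OCc1ccccc1)C(=O)c1cc(OC)c(OCOC)c(OC)c1 | intermediate
8 | (1R,2S)-2-(benzyloxy)-1-[3,5-dimethoxy-4-(methoxymethoxy)phenyl]propan-1-ol | C[C@H](OCc1ccccc1)[C@H](O)c1cc(OC)c(OCOC)c(OC)c1 | intermediate
9 | 5-[(1R,2S)-2-(benzyloxy)-1-(methoxymethoxy)propyl]-1,3-dimethoxy-2-(methoxymethoxy)benzene | C[C@H](OCc1ccccc1)[C@H](OCOC)c1cc(OC)c(OCOC)c(OC)c1 | intermediate
10 | (1R,2S)-1-[3,5-dimethoxy-4-(methoxymethoxy)phenyl]-1-(methoxymethoxy)propan-2-ol | O[C@@H](C)[C@H](OCOC)c1cc(OC)c(OCOC)c(OC)c1 | intermediate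
11 | syringaldehyde (4-hydroxy-3,5-dimethoxybenzaldehyde) | O=Cc1cc(OC)c(O)c(OC)c1 | starting material
12 | 4-formyl-2,6-dimethoxyphenyl sulfurofluoridate | O=Cc1cc(OC)c(OS(=O)(=O)F)c(OC)c1 | intermediate
13 | 4-fluoro-3,5-dimethoxybenzaldehyde | O=Cc1cc(OC)c(F)c(OC)c1 | intermediate
14 | potassium (1R,2S)-1-[3,5-dimethoxy-4-(methoxymethoxy)phenyl]-1-(methoxymethoxy)propan-2-olate (not isolated) | [K+].[O-][C@@H](C)[C@H](OCOC)c1cc(OC)c(OCOC)c(OC)c1 | intermediate
15 | 4-{[(1R,2S)-1-[3,5-dimethoxy-4-(methoxymethoxy)phenyl]-1-(methoxymethoxy)propan-2-yl]oxy}-3,5-dimethoxybenzaldehyde | O=Cc1cc(OC)c(O[C@@H](C)[C@H](OCOC)c2cc(OC)c(OCOC)c(OC)c2)c(OC)c1 | intermediate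
16 | 2-{[(1R,2S)-1-[3,5-dimethoxy-4-(methoxymethoxy)phenyl]-1-(methoxymethoxy)propan-2-yl]oxy}-1,3-dimethoxy-5-[(1E)-prop-1-en-1-yl]benzene | C/C=C/c1cc(OC)c(O[C@@H](C)[C@H](OCOC)c2cc(OC)c(OCOC)c(OC)c2)c(OC)c1 | intermediate
17 | 2-{[(1R,2S)-1-(bromomethoxy)-1-[4-(bromomethoxy)-3,5-dimethoxyphenyl]propan-2-yl]oxy}-1,3-dimethoxy-5-[(1E)-prop-1-en-1-yl]benzene (not isolated) | C/C=C/c1cc(OC)c(O[C@@H](C)[C@H](OCBr)c2cc(OC)c(OCBr)c(OC)c2)c(OC)c1 | intermediate
18 | (1R,2S)-2-{2,6-dimethoxy-4-[(1E)-prop-1-en-1-yl]phenoxy}-1-(4-hydroxy-3,5-dimethoxyphenyl)propan-1-ol | C/C=C/c1cc(OC)c(O[C@@H](C)[C@H](O)c2cc(OC)c(O)c(OC)c2)c(OC)c1 | target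

Total step count: 12. Longest linear sequence: 9 steps (steps 1, 2, 4, 5, 6, 7, 10, 11 and 12, from ethyl (S)-lactate).

Steps most likely to fail

Step 10. Addition to the doubly ortho-substituted C4' may be slow. Hydride transfer from the C8 alkoxide to the aldehyde (Meerwein–Ponndorf–Verley-type redox) or base-induced disproportionation of the aldehyde could then consume the partners. The fallback sets out from 10 and comes back at 15, and forms the ether at the alkyl side by two successive Mitsunobu inversions at C8, so that the net result is again retention. Alcohol 10 would be treated with 4-nitrobenzoic acid, PPh3 and DIAD (toluene, 0 °C → rt) to give the inverted ester (1R,2R)-1-[3,5-dimethoxy-4-(methoxymethoxy)phenyl]-1-(methoxymethoxy)propan-2-yl 4-nitrobenzoate F1. Methanolysis (K2CO3, MeOH, rt) would give the threo alcohol (1R,2R)-1-[3,5-dimethoxy-4-(methoxymethoxy)phenyl]-1-(methoxymethoxy)propan-2-ol F2. A second Mitsunobu reaction of F2 with syringaldehyde 11 as the acidic phenol (PPh3, DIAD, THF, 0 °C → rt) would invert C8 once more and deliver 15.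

Step 9. Fluoride may attack sulfur and not the shielded ring carbon, returning the phenoxide, which then forms a diaryl sulfate with unreacted 12. The fallback sets out from 11 and comes back at 13, and replaces attack on the ring by metal-mediated C–F bond formation. Triflation of 11 (Tf2O, pyridine, CH2Cl2, 0 °C) would give 4-formyl-2,6-dimethoxyphenyl trifluoromethanesulfonate F3. Palladium-catalysed fluorination of F3 ([Pd(cinnamyl)Cl]2, tBuBrettPhos, CsF, toluene, 110 °C) would then give 13. This proceeds by oxidative addition to zerovalent palladium, triflate–fluoride exchange and C–F reductive elimination from the divalent arylpalladium fluoride. The absence of hydrogens ortho to the triflate rules out regioisomeric fluorides.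

Step 12. Trace HBr or the Lewis acid may hydrobrominate or cationically dimerise the electron-rich propenylarene during acetal cleavage or quench. The fallback sets out from 15 and comes back at 18, and moves the acid step in front of the olefination so that the final unmasking is done with fluoride. Aldehyde 15 would be cleaved with Me2BBr (CH2Cl2, –78 °C; aq NaHCO3) by way of the bis(bromomethyl) ether 4-{[(1R,2S)-1-(bromomethoxy)-1-[4-(bromomethoxy)-3,5-dimethoxyphenyl]propan-2-yl]oxy}-3,5-dimethoxybenzaldehyde F4 to the diol 4-{[(1R,2S)-1-hydroxy-1-(4-hydroxy-3,5-dimethoxyphenyl)propan-2-yl]oxy}-3,5-dimethoxybenzaldehyde F5. Silylation (Et3SiCl, imidazole, DMF, rt) would give 4-{[(1R,2S)-1-{3,5-dimethoxy-4-[(triethylsilyl)oxy]phenyl}-1-[(triethylsilyl)oxy]propan-2-yl]oxy}-3,5-dimethoxybenzaldehyde F6. Julia–Kocienski olefination under the conditions of step 11 would give the bis(triethylsilyl) ether triethyl{4-[(1R,2S)-2-{2,6-dimethoxy-4-[(1E)-prop-1-en-1-yl]phenoxy}-1-[(triethylsilyl)oxy]propyl]-2,6-dimethoxyphenoxy}silane F7. Desilylation (Bu4NF, AcOH, THF, 0 °C) would give 18.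

Further compounds
F1 | step 10 | (1R,2R)-1-[3,5-dimethoxy-4-(methoxymethoxy)phenyl]-1-(methoxymethoxy)propan-2-yl 4-nitrobenzoate | O=C(O[C@H](C)[C@H](OCOC)c1cc(OC)c(OCOC)c(OC)c1)c1ccc(cc1)[N+](=O)[O-]
F2 | step 10 | (1R,2R)-1-[3,5-dimethoxy-4-(methoxymethoxy)phenyl]-1-(methoxymethoxy)propan-2-ol | O[C@H](C)[C@H](OCOC)c1cc(OC)c(OCOC)c(OC)c1
F3 | step 9 | 4-formyl-2,6-dimethoxyphenyl trifluoromethanesulfonate | O=Cc1cc(OC)c(OS(=O)(=O)C(F)(F)F)c(OC)c1
F4 | step 12 | 4-{[(1R,2S)-1-(bromomethoxy)-1-[4-(bromomethoxy)-3,5-dimethoxyphenyl]propan-2-yl]oxy}-3,5-dimethoxybenzaldehyde | O=Cc1cc(OC)c(O[C@@H](C)[C@H](OCBr)c2cc(OC)c(OCBr)c(OC)c2)c(OC)c1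
F5 | step 12 | 4-{[(1R,2S)-1-hydroxy-1-(4-hydroxy-3,5-dimethoxyphenyl)propan-2-yl]oxy}-3,5-dimethoxybenzaldehyde | O=Cc1cc(OC)c(O[C@@H](C)[C@H](O)c2cc(OC)c(O)c(OC)c2)c(OC)c1
F6 | step 12 | 4-{[(1R,2S)-1-{3,5-dimethoxy-4-[(triethylsilyl)oxy]phenyl}-1-[(triethylsilyl)oxy]propan-2-yl]oxy}-3,5-dimethoxybenzaldehyde | O=Cc1cc(OC)c(O[C@@H](C)[C@H](O[Si](CC)(CC)CC)c2cc(OC)c(O[Si](CC)(CC)CC)c(OC)c2)c(OC)c1
F7 | step 12 | triethyl{4-[(1R,2S)-2-{2,6-dimethoxy-4-[(1E)-prop-1-en-1-yl]phenoxy}-1-[(triethylsilyl)oxy]propyl]-2,6-dimethoxyphenoxy}silane | C/C=C/c1cc(OC)c(O[C@@H](C)[C@H](O[Si](CC)(CC)CC)c2cc(OC)c(O[Si](CC)(CC)CC)c(OC)c2)c(OC)c1
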